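We start from a rate constant read off the beta run.

| flask | substrate | reagent | temperature | remark | time |
|---|---|---|---|---|---|
| beta | 0.020 M | 0.021 M | 25 °C | the very flask that is asked about, followed so far |  |
| theta | 0.030 M | 0.021 M | 20 °C | run made earlier |  |
| flask | 0.020 M | 0.0210 M | 25 °C |  | 40 h |


beta run (percent of the substrate charged)

| time / h | target / % |
|---|---|
| 3.00 | 65 |
| 8.00 | 76 |
| 15.0 | 81 |
| 40.0 | 81 |

theta run (percent of the substrate charged)

| time / min | target / % |
|---|---|
| 12.0 | 11 |
| 30.0 | 23 |
| 60.0 | 31 |
| 90.0 | 38 |

(scatter of a reading: 2 percentage points)
- Thursday's: at 40 h raise the temperature by 20 K, then wait 20 h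
- Wednesday's: at 40 h take out 90% of the target then present, then wait 20 h
- Friday's: at 40 h add reagent, 100% of the amount charged, then wait 20 h
- Tuesday's: change nothing and wait 20 h more
- what is taken out of target is counted as made
- additions bring no volume worth counting
- target, in percent of the substrate first charged, at 40 h
- which option adds most target ("none" when 2 percentage points or less is all one gets) (Thursday's / Wednesday's / Friday's / Tuesday's / none)
- target present, with what was taken out counted in, in percent of the substrate first charged, after Thursday's
- target present, with what was taken out counted in, in percent of the substrate first charged, after Wednesday's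

In the beta run, the reading 65% at 3.00 h goes into the closed form for a second-order step, 1/c − 1/c₀ = kt. Taking the two charges as equal, it gives a rate constant of 31.0 M⁻¹ h⁻¹, as a reading. But the beta readings stand at 81% from 15.0 h on, so 19.0% of the substrate does not show as target. Is that a slow tail or a stop?

Two times answer this. If target has formed one for one with reagent, 0.00480 M of reagent is left. Free substrate then decays in a pseudo-first-order way, with a drain time, one over rate constant times reagent left, of 6.73 h. Against it stands the flat stretch of 25.0 h, a ratio of 3.71. Nearly all of any substrate free at 15.0 h should have become target, yet the readings did not move beyond their scatter.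

So we read the missing share as no longer free substrate, and expect "none" as best. This assumes a one-way step and live reagent, and we have not proved either.

The forecast gives 81% and names Friday's: “Adding reagent wins either way”. It puts Thursday's at 77% and Wednesday's at 87%.

The flask gives 79.4%, best none, with 79.4% after Thursday's and 79.4% after Wednesday's. At 40.0 h the flask holds 20.6% of the charged substrate as side product, and 0.00838% is still free substrate.

    substrate + reagent → target (k = 37.0 M⁻¹ h⁻¹, Ea = 52.0 kJ mol⁻¹)
    2 substrate → side product (k = 7.40 M⁻¹ h⁻¹, Ea = 48.0 kJ mol⁻¹)
    (constants at 25 °C)

Over 20 h, our drain time reckons 0.008 percentage points of that free substrate into target; Tuesday's computed gain is 0.0082 points, Friday's 0.0084 points.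

A second flask, the same but with 0.0084 M of reagent, has 1.08% of that reagent free at 40.0 h. At that moment the drain time by the step to target is 356 h, far longer than 40 h. The computed second flask keeps 5.7% of its substrate, with 41.5% target.

The earlier runs and the new flask were generated by integration on assumed constants; noise was put on by code.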